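You are asked how much L stays free in solution at the end of each flask, and how that amount runs with the charge of Z.

all flasks: time 40 s
- oak: Z 10 mM
- birch: Z 15 mM
- ash: Z 25 mM

    Z ⇌ J (K1 = 1.0, k1 = 0.0041 /s)
    Z ⇌ L (K2 = 0.53, k2 = 0.0048 /s)
    J → D (k3 = 0.0046 /s)
    E ⇌ L, rate k4*(cs4 - [L]) while solid is left; crystals form when [L] > cs4 (cs4 = 0.41 mM, k4 = 1.2 /s)
    2 J → J2 (k5 = 0.16 /M/s)

- a species is counted by the Z in it: one J2 counts as two
- amounts and yields of L count E too
- where a step has two of a species, its rate is k times that concentration squared, and two are used at each turn
- given per volume of solution although it is solid: E
- the concentration of L that is asked is that of its free form alone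
- "hardly changes" means that all values lie within two and a half points (for a concentration: within two and a half percent of the largest)
- run time (oak): 40 s

* [L] (only what is free in solution) at the end for oak, birch, ash, in this order
* how the row runs (falls all the way / rises all the way / rises, then falls / falls, then rises / hardly changes)

**Main step.** Take the step from Z to L by itself first. Oak starts by feeding L at 0.0480 mM/s, so it reaches the solubility of 0.41 mM after roughly 8.54 s. Ash feeds at 0.120 mM/s and gets there after roughly 3.42 s. Both times are shorter than the run of 40 s, so crystals of E should be forming well before the end.

**Adding crystals.** Crystals take up L in proportion to its excess over the solubility. The quantity to carry is the hold-up time θ, one over the dissolution coefficient, 0.833 s: the excess equals the net feed of L times θ, a quasi-steady state. The net feed is the forward rate from Z less the return of L to Z, which at the solubility is 0.003713 mM/s. Since θ is far shorter than the run, the excess follows the feed of the moment, so the end needs the feed at the end and not its mean over the run. With Z held at its charge, my figure for oak is 0.447 mM.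

**Draining Z.** Z also leaves towards J. Counting both forward steps and neglecting what returns, my count leaves 70.0% of the charge at the end. That lowers my figure for oak to 0.435 mM, and gives 0.449 mM for birch and 0.477 mM for ash.

**The rest.** I leave out the steps that take J onward and the return of J to Z. My row rises all the way, as the feed in ash is larger than in oak and the solubility is the same in each.

**The outcome.** The forecast gives 0.436 mM, 0.451 mM and 0.479 mM, a row that rises all the way, on the ground that “That excess grows with the Z remaining”. The simulation gives 0.436 mM, 0.450 mM and 0.478 mM, and the row rises all the way.

**The ceiling.** Without the ceiling that the crystals set, free L in ash ends at 3.41 mM instead of 0.478 mM, the largest single effect. With the 71.6% of its Z that ash holds at 40.0 s, net feed times θ gives an excess of 0.0685 mM. At 400 s ash holds 9.03% of its Z, so the same θ gives 0.416 mM, and the longer run stands at 0.416 mM.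

The constants were chosen freely; the result is computed.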